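**Strategy.** The depside ester is cut into benzyl olivetolate and a ring A keto acid, and everything rests on cutting the C6–CH2 bond of ring A. Ring A without its chain is 4-methoxysalicylic acid: C1 holds the carboxyl, O2 and O4 are in place, and with O2 benzylated C6–H is the single C–H flanking the carboxyl, the carbon that carries the CH2C(=O)C3H7 chain. A carboxylate-directed, trivalent-rhodium-catalysed coupling of 2-(benzyloxy)-4-methoxybenzoic acid with the butyryl sulfoxonium ylide forms the C6–CH2 bond and the lactone C–O bond in one operation. It gives 8-(benzyloxy)-6-methoxy-3-propylisocoumarin, a neutral, storable mask of the 2-oxopentyl acid. Hydroxide unmasks it; esterification and one hydrogenolysis finish.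

Key step: step 3

Remark: the target has no stereocentre; ring B is carried as its benzyl ester with the 2-hydroxyl free, because that hydroxyl is hydrogen-bonded to the ester carbonyl and only the 4-hydroxyl is acylated, so the last step removes two benzyl groups; benzyl bromide, bases, coupling agents and catalysts are reagents and carry no number.

**Step 1**
Reactants: 1 4-methoxysalicylic acid (2-hydroxy-4-methoxybenzoic acid)
Product: 3 2-(benzyloxy)-4-methoxybenzoic acid, via benzyl 2-(benzyloxy)-4-methoxybenzoate 2 (not isolated)
Conditions: BnBr (2.3 equiv), K2CO3 (3 equiv), DMF, 60 °C; then 4 M aq NaOH, MeOH, 70 °C; then aq HCl, 0 °C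
Reagents that add atoms: benzyl bromide, BrCc1ccccc1; sodium hydroxide, [Na+].[OH-]
Why: Williamson O-alkylation of the phenoxide and SN2 alkylation of the carboxylate give ester 2, whose unhindered benzyl ester is then saponified (hydroxide oxygen ends in the carboxyl group) while the aryl benzyl ether is inert to base.

**Step 2**
Reactants: 4 trimethylsulfoxonium iodide; 5 butyryl chloride
Product: 7 1-(dimethyloxosulfanylidene)pentan-2-one, via dimethylsulfoxonium methylide 6 (not isolated)
Conditions: 4 (3 equiv), KOtBu (3 equiv), THF, reflux, 2 h; then 5 (1 equiv), 0 °C → rt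
Reagents that add atoms: none
Why: Acylation of a sulfur ylide (Corey–Chaykovsky reagent): methylide 6 adds to the acid chloride and a second equivalent of 6 deprotonates the acylsulfoxonium salt, which should give the stabilised, bench-stable β-keto sulfoxonium ylide.

**Step 3**
Reactants: 3 2-(benzyloxy)-4-methoxybenzoic acid; 7 1-(dimethyloxosulfanylidene)pentan-2-one
Product: 9 8-(benzyloxy)-6-methoxy-3-propylisocoumarin, via 2-(benzyloxy)-4-methoxy-6-(2-oxopentyl)benzoic acid 8 (not isolated)
Conditions: [Cp*RhCl2]2 (2.5 mol %), AgSbF6 (10 mol %), NaOAc (30 mol %), 7 (1.5 equiv), HFIP, 90 °C, N2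
Reagents that add atoms: none
Why: Acetate-assisted concerted metalation–deprotonation at the rhodium carboxylate of 3 cleaves C6–H and gives a five-membered rhodacycle; ylide 7 binds through carbon and loses dimethyl sulfoxide to a rhodium carbene, 1,1-migratory insertion forms the C6–CH bond, and protonolysis releases keto acid 8 and the trivalent rhodium catalyst without an external oxidant. The closest known reaction type is the trivalent-rhodium (or divalent-ruthenium) catalysed coupling of benzoic acids with α-acyl sulfoxonium ylides to 3-substituted isocoumarins. The ring closes by C–O bond formation when the carboxyl oxygen adds to the ketone carbonyl (6-exo-trig) and the hemiketal loses water, which the hot fluorinated alcohol favours. No stereocentre is formed. The step needs site selectivity for a single ortho C–H and chemoselectivity for C–H insertion over O–H insertion of the carbene: the O2 benzyl ether occupies the other ortho position, so only C6–H can be metalated and a second functionalisation is impossible, the ether also prevents salicylate-type O,O-chelation of rhodium, and C3–H and C5–H cannot be reached from the carboxylate. The neutral lactone 9 should be separable from unreacted acid 3 by a hydrogencarbonate wash.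

**Step 4**
Reactants: 9 8-(benzyloxy)-6-methoxy-3-propylisocoumarin
Product: 8 2-(benzyloxy)-4-methoxy-6-(2-oxopentyl)benzoic acid
Conditions: LiOH·H2O (3 equiv), THF/H2O (3:1), 50 °C; then 1 M HCl, 0 °C, to pH 3
Reagents that add atoms: lithium hydroxide, [Li+].[OH-]
Why: Saponification of an enol lactone: hydroxide attacks C1, the enolate leaving group tautomerises to the ketone and carboxylate formation makes the opening irreversible, while cold acidification without heating should keep the isolated keto acid from dehydrating back to 9.

**Step 5**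
Reactants: 10 olivetolic acid (2,4-dihydroxy-6-pentylbenzoic acid)
Product: 11 benzyl 2,4-dihydroxy-6-pentylbenzoate (benzyl olivetolate)
Conditions: BnBr (1.05 equiv), KHCO3 (1.2 equiv), DMF, rt
Reagents that add atoms: benzyl bromide, BrCc1ccccc1
Why: SN2 alkylation of the carboxylate: hydrogencarbonate deprotonates only the carboxylic acid and not the phenols, so one equivalent of benzyl bromide at room temperature should give the ester without O-benzylation and without thermal decarboxylation.

**Step 6**
Reactants: 8 2-(benzyloxy)-4-methoxy-6-(2-oxopentyl)benzoic acid; 11 benzyl 2,4-dihydroxy-6-pentylbenzoate (1.1 equiv)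
Product: 12 benzyl 4-{[2-(benzyloxy)-4-methoxy-6-(2-oxopentyl)benzoyl]oxy}-2-hydroxy-6-pentylbenzoate
Conditions: DCC (1.2 equiv), DMAP (0.2 equiv), CH2Cl2, 0 °C → rt
Reagents that add atoms: none
Why: Steglich esterification: DMAP relays the O-acylisourea of 8 to the 4-hydroxyl of 11, the only nucleophilic phenol because the 2-hydroxyl is hydrogen-bonded to and shielded by the benzyl ester; low temperature disfavours attack of the side-chain enol on the activated acyl group, and any 9 formed that way is recycled through step 4.

**Step 7**
Reactants: 12 benzyl 4-{[2-(benzyloxy)-4-methoxy-6-(2-oxopentyl)benzoyl]oxy}-2-hydroxy-6-pentylbenzoate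
Product: 13 glomelliferic acid
Conditions: H2 (1 atm), 10% Pd/C, EtOAc, rt
Reagents that add atoms: none
Why: Catalytic hydrogenolysis of the two benzylic C–O bonds (aryl benzyl ether and benzyl ester) should free the phenol and the acid, while the dialkyl ketone, the depside ester and the aryl methyl ether are not reduced at one atmosphere and room temperature.

**Compound list**
1 | 4-methoxysalicylic acid (2-hydroxy-4-methoxybenzoic acid) | COc1ccc(C(=O)O)c(O)c1 | starting material
2 | benzyl 2-(benzyloxy)-4-methoxybenzoate | COc1ccc(C(=O)OCc2ccccc2)c(OCc2ccccc2)c1 | intermediate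
3 | 2-(benzyloxy)-4-methoxybenzoic acid | COc1ccc(C(=O)O)c(OCc2ccccc2)c1 | intermediate
4 | trimethylsulfoxonium iodide | C[S+](C)(C)=O.[I-] | starting material
5 | butyryl chloride | CCCC(=O)Cl | starting material
6 | dimethylsulfoxonium methylide | C=S(C)(C)=O | intermediate
7 | 1-(dimethyloxosulfanylidene)pentan-2-one | CCCC(=O)C=S(C)(C)=O | intermediate
8 | 2-(benzyloxy)-4-methoxy-6-(2-oxopentyl)benzoic acid | CCCC(=O)Cc1cc(OC)cc(OCc2ccccc2)c1C(=O)O | intermediate
9 | 8-(benzyloxy)-6-methoxy-3-propylisocoumarin (8-(benzyloxy)-6-methoxy-3-propyl-1H-isochromen-1-one) | CCCC1=Cc2cc(OC)cc(OCc3ccccc3)c2C(=O)O1 | intermediate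
10 | olivetolic acid (2,4-dihydroxy-6-pentylbenzoic acid) | CCCCCc1cc(O)cc(O)c1C(=O)O | starting material
11 | benzyl 2,4-dihydroxy-6-pentylbenzoate | CCCCCc1cc(O)cc(O)c1C(=O)OCc1ccccc1 | intermediate
12 | benzyl 4-{[2-(benzyloxy)-4-methoxy-6-(2-oxopentyl)benzoyl]oxy}-2-hydroxy-6-pentylbenzoate | CCCCCc1cc(OC(=O)c2c(OCc3ccccc3)cc(OC)cc2CC(=O)CCC)cc(O)c1C(=O)OCc1ccccc1 | intermediate
13 | glomelliferic acid | CCCCCc1cc(OC(=O)c2c(O)cc(OC)cc2CC(=O)CCC)cc(O)c1C(=O)O | target

**Step count.** Total: 7 steps. Longest linear sequence: 5 steps (steps 1, 3, 4, 6, 7, from 1 to 13).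

**Steps most likely to fail**

Step 3 (key step).
- Risk: the carboxylate of the electron-rich ortho-alkoxy acid may bind the cationic rhodium too weakly for C6–H cleavage, or the carbene may be diverted into O–H insertion with the acid and into ylide dimerisation.
- Fallback: the classical homophthalic acid annulation, which sets out from butyryl chloride 5 and comes back at isocoumarin 9.
- Commercial 3,5-dimethoxyhomophthalic acid (COc1cc(CC(=O)O)c(C(=O)O)c(OC)c1) is heated with excess 5 at 200 °C. C-acylation of the derived anhydride, recyclisation and decarboxylation should give 6,8-dimethoxy-3-propylisocoumarin F1.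
- BCl3 in CH2Cl2 at −78 → 0 °C should cleave only the methyl ether peri to the lactone carbonyl, through a boron chelate, to 8-hydroxy-6-methoxy-3-propylisocoumarin F2.
- BnBr and K2CO3 in DMF at 60 °C convert F2 into 9.

Step 6.
- Risk: enolisation of the side-chain ketone lets its oxygen attack the activated acyl group through a six-membered transition state, so the hindered, doubly ortho-substituted acid may close back to the enol lactone faster than the phenol is acylated.
- Fallback: the ketone is masked before any acyl activation; the sequence sets out from 8 and comes back at 12.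
- MeI and KHCO3 in DMF alkylate the carboxylate, without acyl activation, to methyl 2-(benzyloxy)-4-methoxy-6-(2-oxopentyl)benzoate F3.
- 1,2-Bis(trimethylsilyloxy)ethane with catalytic TMSOTf in CH2Cl2 at −78 °C (Noyori ketalisation) gives methyl 2-(benzyloxy)-4-methoxy-6-[(2-propyl-1,3-dioxolan-2-yl)methyl]benzoate F4.
- KOH in aqueous DMSO at 90 °C saponifies the hindered ester to 2-(benzyloxy)-4-methoxy-6-[(2-propyl-1,3-dioxolan-2-yl)methyl]benzoic acid F5.
- F5 is coupled with 11 (DCC, DMAP, CH2Cl2) to benzyl 4-({2-(benzyloxy)-4-methoxy-6-[(2-propyl-1,3-dioxolan-2-yl)methyl]benzoyl}oxy)-2-hydroxy-6-pentylbenzoate F6.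
- PPTS in wet acetone at 50 °C removes the dioxolane and gives 12.

Step 2.
- Risk: the basic methylide may dehydrochlorinate the enolisable acid chloride to a ketene, which oligomerises or leads to double acylation of the ylide.
- Fallback: a milder acyl donor; the sequence sets out from 5 and comes back at 7.
- 5 with 4-nitrophenol and Et3N in CH2Cl2 gives 4-nitrophenyl butanoate F7.
- F7 is added to methylide 6 (from 4 and KOtBu) in THF at room temperature; the aryl ester should acylate the ylide without ketene formation and give 7.

**Further compounds**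
F1 | step 3 | 6,8-dimethoxy-3-propylisocoumarin | CCCC1=Cc2cc(OC)cc(OC)c2C(=O)O1
F2 | step 3 | 8-hydroxy-6-methoxy-3-propylisocoumarin | CCCC1=Cc2cc(OC)cc(O)c2C(=O)O1
F3 | step 6 | methyl 2-(benzyloxy)-4-methoxy-6-(2-oxopentyl)benzoate | CCCC(=O)Cc1cc(OC)cc(OCc2ccccc2)c1C(=O)OC
F4 | step 6 | methyl 2-(benzyloxy)-4-methoxy-6-[(2-propyl-1,3-dioxolan-2-yl)methyl]benzoate | CCCC1(Cc2cc(OC)cc(OCc3ccccc3)c2C(=O)OC)OCCO1
F5 | step 6 | 2-(benzyloxy)-4-methoxy-6-[(2-propyl-1,3-dioxolan-2-yl)methyl]benzoic acid | CCCC1(Cc2cc(OC)cc(OCc3ccccc3)c2C(=O)O)OCCO1
F6 | step 6 | benzyl 4-({2-(benzyloxy)-4-methoxy-6-[(2-propyl-1,3-dioxolan-2-yl)methyl]benzoyl}oxy)-2-hydroxy-6-pentylbenzoate | CCCCCc1cc(OC(=O)c2c(OCc3ccccc3)cc(OC)cc2CC2(CCC)OCCO2)cc(O)c1C(=O)OCc1ccccc1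
F7 | step 2 | 4-nitrophenyl butanoate | CCCC(=O)Oc1ccc([N+](=O)[O-])cc1
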